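The numbers in the tables were generated by integration on assumed constants.

The reading that matters on the repeat of this flask comes at 3.0 min, and what I have to decide before charging is whether the charge can stay as it stands.

- east: free monomer 0.25 M; protic impurity 0.125 M; initiator 0.57 mM; the very flask that is asked about, followed so far
- flask: free monomer 0.25 M; protic impurity 0.125 M; initiator 0.57 mM; time 3.0 min

east run (percent of the free monomer charged)

| time / s | monomer in chains / % | free monomer / % |
|---|---|---|
| 10.0 | 1.0 | 96.7 |
| 12.0 | 1.1 | 95.3 |
| 20.0 | 2.0 | 93.1 |
| 30.0 | 4.2 | 90.3 |
| 50.0 | 6.1 | 81.2 |
| 90.0 | 14.3 | 68.5 |

(scatter of a reading: 1 percentage point)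

- the average divides the monomer in chains by the number of chains begun, living and dead together
- the earlier runs do not show the number of chains; that part of a forecast is a guess

1. whether the average number of monomer units in a chain (chains begun, living or dead) reaches 90 by 3.0 min (no / yes)
2. average number of monomer units in a chain (chains begun, living or dead) at 3.0 min

I work in powers of ten. Free monomer charged over initiator charged is 439, and this charge ratio turns a fraction of the charge in chains into an average length (the number-average degree of polymerization), provided every initiator has begun one chain, a guess these readings can't test. Its logarithm is 2.64 and that of the wanted 90 is 1.95, so the two lie 0.688 apart, and 20.5% of the charge has to stand in chains.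

The last reading of this flask gives 14.3% at 90.0 s, and the last stretch added 8.2 percentage points in 40.0 s, each reading carrying 1 point of scatter. To arrive by 3.0 min the pace need be a third of that, so I leave the charge alone and answer yes. Carried on at the read pace, my reckoning puts the crossing at 2.01 min and the length at 3.0 min at 144, an estimate I expect to sit high, since I expect the pace to ease as free monomer falls.

The forecast says yes with an average of 135, judging that “reaching 90 is likely”. The flask gives yes, with an average of 115.

    free monomer + living end → monomer in chains + living end, rate k1*[living end]*[free monomer] (k = 5.33 M⁻¹ s⁻¹)
    protic impurity + free monomer → quenched substrate (k = 0.0214 M⁻¹ s⁻¹)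
    free monomer + initiator → living end + monomer in chains (k = 0.184 M⁻¹ s⁻¹)
    monomer in chains + living end → free monomer + living end, rate k4*[living end] as long as [monomer in chains] is above zero (k = 0.182 s⁻¹)

In this flask 26.1% of the charge stands in chains at 3.00 min, which the charge ratio turns into 115, and the wanted length is passed at 2.20 min. At 3.00 min this flask still makes monomer in chains 3.59 times faster than it uses it up, each step taken net.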